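**Strategy**

Everything rests on cutting the O1–C2 bond of the dihydrobenzofuran. Because the hydroxyl of ring B lies para to the carbon that carries C2, oxidation of that phenol turns C2 into an electrophilic methide carbon, and the ring A oxygen O1 is placed three atoms from it. One operation, Ag2O on the open-chain diarylpropanol 18, thus forms the quinone methide and closes the five-membered ring, creating C2 trans to the C3 centre that an auxiliary-controlled alkylation set earlier. The precursor is an (R)-2,3-diarylpropan-1-ol with both phenols free and a formyl group on ring A, which keeps ring A out of the oxidation and is finally extended to the (E)-acrylic acid.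

Key step: step 12

Remark: ring A is the benzene ring of the benzofuran, ring B the 4-hydroxy-3,5-dimethoxyphenyl ring, and O1, C2, C3 follow benzofuran numbering; the target is the trans-(2S,3R) isomer, which corresponds to the (R) configuration of 18, and (2-ethoxy-2-oxoethyl)zinc bromide is assumed to be bought as a solution.

**Route**

Step 1
Reactants: 1 5-iodovanillin (4-hydroxy-3-iodo-5-methoxybenzaldehyde)
Product: 2 4-(benzyloxy)-3-iodo-5-methoxybenzaldehyde
Conditions: BnBr, K2CO3, DMF, 60 °C
Reagents that add atoms: benzyl bromide, BrCc1ccccc1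
Why: Williamson ether synthesis, in which the phenoxide of 1 (made acidic by the para formyl group) is O-benzylated to an ether that lasts until the hydrogenolysis in step 11.

Step 2
Reactants: 2 4-(benzyloxy)-3-iodo-5-methoxybenzaldehyde
Product: 3 2-[4-(benzyloxy)-3-iodo-5-methoxyphenyl]-1,3-dioxolane
Conditions: HOCH2CH2OH, TsOH·H2O (cat.), toluene, reflux, Dean–Stark trap
Reagents that add atoms: ethylene glycol, OCCO
Why: Acid-catalysed acetalisation driven by azeotropic removal of water, which masks the aldehyde against the zinc enolate, the sodium enolate and LiBH4 of later steps and proceeds normally because the phenol is already etherified.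

Step 3
Reactants: 3 2-[4-(benzyloxy)-3-iodo-5-methoxyphenyl]-1,3-dioxolane; 4 (2-ethoxy-2-oxoethyl)zinc bromide
Product: 5 ethyl [2-(benzyloxy)-5-(1,3-dioxolan-2-yl)-3-methoxyphenyl]acetate
Conditions: Pd2(dba)3 (cat.), XPhos (cat.), THF, 60 °C
Reagents that add atoms: none
Why: Negishi-type cross-coupling of a Reformatsky reagent, in which oxidative addition of the aryl iodide to zerovalent palladium, transmetalation of the zinc ester enolate and reductive elimination form the aryl–CH2 bond while acetal and benzyl ether stay inert.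

Step 4
Reactants: 5 ethyl [2-(benzyloxy)-5-(1,3-dioxolan-2-yl)-3-methoxyphenyl]acetate
Product: 6 [2-(benzyloxy)-5-(1,3-dioxolan-2-yl)-3-methoxyphenyl]acetic acid
Conditions: LiOH, THF–H2O, rt; then AcOH to pH 4–5, 0 °C
Reagents that add atoms: lithium hydroxide, [Li+].[OH-]
Why: Saponification of the ethyl ester by hydroxide (acyl–oxygen cleavage), with acidification stopped at pH 4–5 in the cold so that the acid-labile dioxolane is kept.

Step 5
Reactants: 6 [2-(benzyloxy)-5-(1,3-dioxolan-2-yl)-3-methoxyphenyl]acetic acid; 7 (4R)-4-benzyl-1,3-oxazolidin-2-one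
Product: 9 (4R)-4-benzyl-3-{[2-(benzyloxy)-5-(1,3-dioxolan-2-yl)-3-methoxyphenyl]acetyl}-1,3-oxazolidin-2-one, via mixed pivalic anhydride 8 (not isolated)
Conditions: t-BuCOCl, Et3N, THF, −20 °C; then 7, LiCl, rt
Reagents that add atoms: none
Why: N-Acylation of the Evans auxiliary through a mixed anhydride, where LiCl and Et3N activate the oxazolidinone N–H and the nucleophile attacks the unhindered arylacetyl carbonyl of 8 rather than the pivaloyl one.

Step 6
Reactants: 10 syringaldehyde (4-hydroxy-3,5-dimethoxybenzaldehyde)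
Product: 11 4-(benzyloxy)-3,5-dimethoxybenzaldehyde
Conditions: BnBr, K2CO3, DMF, 60 °C
Reagents that add atoms: benzyl bromide, BrCc1ccccc1
Why: Williamson ether synthesis on the acidic para-formyl phenol, giving the benzyl ether that is removed together with the ring A benzyl ether in step 11.

Step 7
Reactants: 11 4-(benzyloxy)-3,5-dimethoxybenzaldehyde
Product: 12 [4-(benzyloxy)-3,5-dimethoxyphenyl]methanol
Conditions: NaBH4, MeOH–THF, 0 °C
Reagents that add atoms: none
Why: Hydride reduction of an aromatic aldehyde to the benzylic alcohol, a transformation that no other group in 11 can interfere with.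

Step 8
Reactants: 12 [4-(benzyloxy)-3,5-dimethoxyphenyl]methanol
Product: 13 2-(benzyloxy)-5-(bromomethyl)-1,3-dimethoxybenzene
Conditions: PBr3, CH2Cl2, 0 °C
Reagents that add atoms: phosphorus tribromide, BrP(Br)Br
Why: Bromination of a benzylic alcohol with PBr3 through a phosphite ester and SN2 displacement by bromide, fast at 0 °C for this electron-rich benzylic position and giving a bromide that is used without storage.

Step 9
Reactants: 9 (4R)-4-benzyl-3-{[2-(benzyloxy)-5-(1,3-dioxolan-2-yl)-3-methoxyphenyl]acetyl}-1,3-oxazolidin-2-one; 13 2-(benzyloxy)-5-(bromomethyl)-1,3-dimethoxybenzene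
Product: 15 (4R)-4-benzyl-3-[(2R)-2-[2-(benzyloxy)-5-(1,3-dioxolan-2-yl)-3-methoxyphenyl]-3-[4-(benzyloxy)-3,5-dimethoxyphenyl]propanoyl]-1,3-oxazolidin-2-one, via sodium enolate 14 (not isolated)
Conditions: NaN(SiMe3)2, THF, −78 °C; then 13, −78 to −30 °C
Reagents that add atoms: none
Why: Evans asymmetric alkylation, in which the chelated (Z)-sodium enolate 14 is shielded on one face by the C4 benzyl group of the (R)-auxiliary, so that the reactive benzylic bromide 13 is taken up on the opposite (Re) face of the α-carbon and the (R) centre that becomes C3 is set.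

Step 10
Reactants: 15 (4R)-4-benzyl-3-[(2R)-2-[2-(benzyloxy)-5-(1,3-dioxolan-2-yl)-3-methoxyphenyl]-3-[4-(benzyloxy)-3,5-dimethoxyphenyl]propanoyl]-1,3-oxazolidin-2-one
Product: 16 (2R)-2-[2-(benzyloxy)-5-(1,3-dioxolan-2-yl)-3-methoxyphenyl]-3-[4-(benzyloxy)-3,5-dimethoxyphenyl]propan-1-ol
Conditions: LiBH4, H2O (1 equiv), THF, 0 °C
Reagents that add atoms: none
Why: Reductive cleavage of the N-acyl oxazolidinone by LiBH4, which attacks the exocyclic carbonyl and reduces it to the primary alcohol under non-enolising conditions, so that the α-aryl stereocentre is carried over unchanged and auxiliary 7 is released for recovery.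

Step 11
Reactants: 16 (2R)-2-[2-(benzyloxy)-5-(1,3-dioxolan-2-yl)-3-methoxyphenyl]-3-[4-(benzyloxy)-3,5-dimethoxyphenyl]propan-1-ol
Product: 18 4-hydroxy-3-[(2R)-1-hydroxy-3-(4-hydroxy-3,5-dimethoxyphenyl)propan-2-yl]-5-methoxybenzaldehyde, via debenzylated dioxolane 17 (not isolated)
Conditions: H2 (1 atm), 10% Pd/C, EtOAc, rt; filter; then 1 M aq. HCl, THF, rt
Reagents that add atoms: water, O
Why: Catalytic hydrogenolysis of the two aryl benzyl ethers in neutral ethyl acetate, where the dioxolane should persist, followed by acid-catalysed acetal hydrolysis, leaves a stereocentre that has no adjacent carbonyl group and therefore cannot epimerise.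

Step 12
Reactants: 18 4-hydroxy-3-[(2R)-1-hydroxy-3-(4-hydroxy-3,5-dimethoxyphenyl)propan-2-yl]-5-methoxybenzaldehyde
Product: 20 (2S,3R)-2-(4-hydroxy-3,5-dimethoxyphenyl)-3-(hydroxymethyl)-7-methoxy-2,3-dihydro-1-benzofuran-5-carbaldehyde, via para-quinone methide 19 (not isolated)
Conditions: Ag2O (1.5 equiv), CH2Cl2, rt, dark
Reagents that add atoms: none
Why: Ag2O removes two electrons and two protons from the ring B phenol, whose two ortho methoxy groups block radical coupling, so that the phenoxyl stage collapses to the para-quinone methide 19 in which C2 is the exocyclic electrophilic carbon. The ring A oxygen O1 then adds to C2 in an intramolecular 1,6-conjugate addition that makes the O1–C2 bond and returns ring B to its aromatic state. The closest known reaction types are the Ag2O oxidation of 4-alkyl-2,6-dimethoxyphenols to para-quinone methides and the conjugate addition of phenols to such methides. The dihydrofuran ring closes in the 5-exo-trig mode. The new C2 centre is controlled by the C3 centre set in step 9: O1 attacks the methide face that puts the aryl group anti to the hydroxymethyl group, and since the phenoxide addition can revert on the basic silver surface, the more stable trans (2S,3R) isomer should dominate in any case. The step needs oxidation of ring B in preference to ring A, the aldehyde and the product; the formyl group para to the ring A hydroxyl makes that phenol acidic, hard to oxidise and free to act as the nucleophile, the primary alcohol could only close a four-membered ring, and a small excess of Ag2O in dry CH2Cl2 limits further oxidation.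

Step 13
Reactants: 20 (2S,3R)-2-(4-hydroxy-3,5-dimethoxyphenyl)-3-(hydroxymethyl)-7-methoxy-2,3-dihydro-1-benzofuran-5-carbaldehyde; 21 malonic acid
Product: 23 (2E)-3-[(2S,3R)-2-(4-hydroxy-3,5-dimethoxyphenyl)-3-(hydroxymethyl)-7-methoxy-2,3-dihydro-1-benzofuran-5-yl]prop-2-enoic acid, via arylidenemalonic acid 22 (not isolated)
Conditions: pyridine, piperidine (cat.), 80 °C
Reagents that add atoms: none
Why: Knoevenagel–Doebner condensation, in which the piperidine-catalysed condensation gives the arylidenemalonic acid 22 that decarboxylates in warm pyridine to the more stable (E)-acrylic acid, conditions under which free phenols and alcohols are routinely tolerated and the ring stereocentres, already in the favoured trans arrangement, are not at risk.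

**Compound list**

1 | 5-iodovanillin (4-hydroxy-3-iodo-5-methoxybenzaldehyde) | COc1cc(C=O)cc(I)c1O | starting material
2 | 4-(benzyloxy)-3-iodo-5-methoxybenzaldehyde | COc1cc(C=O)cc(I)c1OCc1ccccc1 | intermediate
3 | 2-[4-(benzyloxy)-3-iodo-5-methoxyphenyl]-1,3-dioxolane | COc1cc(C2OCCO2)cc(I)c1OCc1ccccc1 | intermediate
4 | (2-ethoxy-2-oxoethyl)zinc bromide | CCOC(=O)C[Zn]Br | starting material
5 | ethyl [2-(benzyloxy)-5-(1,3-dioxolan-2-yl)-3-methoxyphenyl]acetate | CCOC(=O)Cc1cc(C2OCCO2)cc(OC)c1OCc1ccccc1 | intermediate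
6 | [2-(benzyloxy)-5-(1,3-dioxolan-2-yl)-3-methoxyphenyl]acetic acid | OC(=O)Cc1cc(C2OCCO2)cc(OC)c1OCc1ccccc1 | intermediate
7 | (4R)-4-benzyl-1,3-oxazolidin-2-one | O=C1N[C@H](Cc2ccccc2)CO1 | starting material
8 | [2-(benzyloxy)-5-(1,3-dioxolan-2-yl)-3-methoxyphenyl]acetic 2,2-dimethylpropanoic anhydride | CC(C)(C)C(=O)OC(=O)Cc1cc(C2OCCO2)cc(OC)c1OCc1ccccc1 | intermediate (not isolated)
9 | (4R)-4-benzyl-3-{[2-(benzyloxy)-5-(1,3-dioxolan-2-yl)-3-methoxyphenyl]acetyl}-1,3-oxazolidin-2-one | O=C(Cc1cc(C2OCCO2)cc(OC)c1OCc1ccccc1)N1C(=O)OC[C@H]1Cc1ccccc1 | intermediate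
10 | syringaldehyde (4-hydroxy-3,5-dimethoxybenzaldehyde) | COc1cc(C=O)cc(OC)c1O | starting material
11 | 4-(benzyloxy)-3,5-dimethoxybenzaldehyde | COc1cc(C=O)cc(OC)c1OCc1ccccc1 | intermediate
12 | [4-(benzyloxy)-3,5-dimethoxyphenyl]methanol | COc1cc(CO)cc(OC)c1OCc1ccccc1 | intermediate
13 | 2-(benzyloxy)-5-(bromomethyl)-1,3-dimethoxybenzene | COc1cc(CBr)cc(OC)c1OCc1ccccc1 | intermediate
14 | sodium (Z)-1-[(4R)-4-benzyl-2-oxo-1,3-oxazolidin-3-yl]-2-[2-(benzyloxy)-5-(1,3-dioxolan-2-yl)-3-methoxyphenyl]ethen-1-olate | [Na+].[O-]/C(=C\c1cc(C2OCCO2)cc(OC)c1OCc1ccccc1)N1C(=O)OC[C@H]1Cc1ccccc1 | intermediate (not isolated)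
15 | (4R)-4-benzyl-3-[(2R)-2-[2-(benzyloxy)-5-(1,3-dioxolan-2-yl)-3-methoxyphenyl]-3-[4-(benzyloxy)-3,5-dimethoxyphenyl]propanoyl]-1,3-oxazolidin-2-one | O=C([C@H](Cc1cc(OC)c(OCc2ccccc2)c(OC)c1)c1cc(C2OCCO2)cc(OC)c1OCc1ccccc1)N1C(=O)OC[C@H]1Cc1ccccc1 | intermediate
16 | (2R)-2-[2-(benzyloxy)-5-(1,3-dioxolan-2-yl)-3-methoxyphenyl]-3-[4-(benzyloxy)-3,5-dimethoxyphenyl]propan-1-ol | OC[C@H](Cc1cc(OC)c(OCc2ccccc2)c(OC)c1)c1cc(C2OCCO2)cc(OC)c1OCc1ccccc1 | intermediate
17 | 4-(1,3-dioxolan-2-yl)-2-[(2R)-1-hydroxy-3-(4-hydroxy-3,5-dimethoxyphenyl)propan-2-yl]-6-methoxyphenol | OC[C@H](Cc1cc(OC)c(O)c(OC)c1)c1cc(C2OCCO2)cc(OC)c1O | intermediate (not isolated)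
18 | 4-hydroxy-3-[(2R)-1-hydroxy-3-(4-hydroxy-3,5-dimethoxyphenyl)propan-2-yl]-5-methoxybenzaldehyde | OC[C@H](Cc1cc(OC)c(O)c(OC)c1)c1cc(C=O)cc(OC)c1O | intermediate
19 | 3-[(2R)-3-(3,5-dimethoxy-4-oxocyclohexa-2,5-dien-1-ylidene)-1-hydroxypropan-2-yl]-4-hydroxy-5-methoxybenzaldehyde | OC[C@H](C=C1C=C(OC)C(=O)C(OC)=C1)c1cc(C=O)cc(OC)c1O | intermediate (not isolated)
20 | (2S,3R)-2-(4-hydroxy-3,5-dimethoxyphenyl)-3-(hydroxymethyl)-7-methoxy-2,3-dihydro-1-benzofuran-5-carbaldehyde | COc1cc([C@H]2Oc3c(OC)cc(C=O)cc3[C@@H]2CO)cc(OC)c1O | intermediate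
21 | malonic acid | OC(=O)CC(=O)O | starting material
22 | 2-{[(2S,3R)-2-(4-hydroxy-3,5-dimethoxyphenyl)-3-(hydroxymethyl)-7-methoxy-2,3-dihydro-1-benzofuran-5-yl]methylidene}propanedioic acid | COc1cc([C@H]2Oc3c(OC)cc(C=C(C(=O)O)C(=O)O)cc3[C@@H]2CO)cc(OC)c1O | intermediate (not isolated)
23 | (2E)-3-[(2S,3R)-2-(4-hydroxy-3,5-dimethoxyphenyl)-3-(hydroxymethyl)-7-methoxy-2,3-dihydro-1-benzofuran-5-yl]prop-2-enoic acid | COc1cc([C@H]2Oc3c(OC)cc(/C=C/C(=O)O)cc3[C@@H]2CO)cc(OC)c1O | target

**Step count**

Total: 13 steps. Longest linear sequence: 10 steps (steps 1–5 and 9–13); steps 6–8 form the side branch to bromide 13.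

**Steps most likely to fail**

Step 12. What may go wrong is oxidation running past the dihydrobenzofuran at the benzylic position next to ring B, oxidation of the aldehyde on the silver surface, or tautomerisation of the methide to a stilbene before O1 closes. The fallback reaches the same methide by dehydration instead of oxidation; it sets out from acid 6 and aldehyde 11 and comes back to the route at 20.
- Acid 6 is activated as anhydride 8 exactly as in step 5, but is coupled to (4S)-4-benzyl-1,3-oxazolidin-2-one, which should give the enantiomeric-auxiliary imide F1.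
- Its dibutylboron (Z)-enolate (Bu2BOTf, i-Pr2NEt, CH2Cl2, −78 to 0 °C) is condensed with 11 in an Evans syn aldol reaction to the (2S,3S)-β-hydroxy imide F2. The boron enolate reacts through a non-chelated chair transition state on the enolate face opposite to the one used by the chelated sodium enolate of step 9, which is why the (S)-auxiliary is needed to obtain the C3 configuration of 16.
- LiBH4 should release the (1S,2R)-1,3-diol F3, and hydrogenolysis (H2, Pd/C, EtOAc) the debenzylated diol F4.
- Dilute HCl in aqueous THF hydrolyses the dioxolane to the hydroxy aldehyde F5 and ionises its para-hydroxybenzylic alcohol to methide 19, which closes to 20. The carbinol configuration is erased in this last operation, so only the C3 centre has to be controlled.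

Step 9. What may go wrong is loss of the auxiliary anion from the arylacetyl enolate to give a ketene, incomplete alkylation of the hindered enolate, or erosion of facial selectivity. The fallback sets the centre by asymmetric hydrogenation; it sets out from 6 and 11 and comes back at 16.
- Perkin condensation of 6 with 11 (Ac2O, Et3N, 100 °C) should give the (E)-2,3-diarylacrylic acid F6.
- Enantioselective hydrogenation with the cationic complex [Ir(cod)(SpinPHOX)]BArF (H2, Et3N, MeOH), the ligand enantiomer being chosen to deliver the (R) product, should give the (R)-2,3-diarylpropanoic acid F7. A homogeneous catalyst leaves benzyl ethers and dioxolane untouched.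
- BH3·THF at 0 °C reduces F7 to 16.

Step 3. What may go wrong is slow transmetalation of the zinc enolate onto the ortho-alkoxy arylpalladium iodide, so that proto-deiodination or homocoupling takes over. The fallback replaces the palladium coupling by a copper-catalysed malonate arylation; it sets out from 3 and comes back at 5.
- Iodide 3 is coupled with diethyl malonate (CuI, 2-picolinic acid, Cs2CO3, dioxane, 70 °C) to the diethyl arylmalonate F8.
- Krapcho dealkoxycarbonylation (LiCl, wet DMSO, 150 °C) removes one ester group under neutral conditions that the dioxolane tolerates and gives 5.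

**Further compounds**

F1 | step 12 | (4S)-4-benzyl-3-{[2-(benzyloxy)-5-(1,3-dioxolan-2-yl)-3-methoxyphenyl]acetyl}-1,3-oxazolidin-2-one | O=C(Cc1cc(C2OCCO2)cc(OC)c1OCc1ccccc1)N1C(=O)OC[C@@H]1Cc1ccccc1
F2 | step 12 | (4S)-4-benzyl-3-[(2S,3S)-2-[2-(benzyloxy)-5-(1,3-dioxolan-2-yl)-3-methoxyphenyl]-3-[4-(benzyloxy)-3,5-dimethoxyphenyl]-3-hydroxypropanoyl]-1,3-oxazolidin-2-one | O=C([C@H]([C@H](O)c1cc(OC)c(OCc2ccccc2)c(OC)c1)c1cc(C2OCCO2)cc(OC)c1OCc1ccccc1)N1C(=O)OC[C@@H]1Cc1ccccc1
F3 | step 12 | (1S,2R)-2-[2-(benzyloxy)-5-(1,3-dioxolan-2-yl)-3-methoxyphenyl]-1-[4-(benzyloxy)-3,5-dimethoxyphenyl]propane-1,3-diol | OC[C@H]([C@H](O)c1cc(OC)c(OCc2ccccc2)c(OC)c1)c1cc(C2OCCO2)cc(OC)c1OCc1ccccc1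
F4 | step 12 | (1S,2R)-2-[5-(1,3-dioxolan-2-yl)-2-hydroxy-3-methoxyphenyl]-1-(4-hydroxy-3,5-dimethoxyphenyl)propane-1,3-diol | OC[C@H]([C@H](O)c1cc(OC)c(O)c(OC)c1)c1cc(C2OCCO2)cc(OC)c1O
F5 | step 12 | 3-[(1S,2R)-1,3-dihydroxy-1-(4-hydroxy-3,5-dimethoxyphenyl)propan-2-yl]-4-hydroxy-5-methoxybenzaldehyde | OC[C@H]([C@H](O)c1cc(OC)c(O)c(OC)c1)c1cc(C=O)cc(OC)c1O
F6 | step 9 | (2E)-2-[2-(benzyloxy)-5-(1,3-dioxolan-2-yl)-3-methoxyphenyl]-3-[4-(benzyloxy)-3,5-dimethoxyphenyl]prop-2-enoic acid | OC(=O)/C(=C/c1cc(OC)c(OCc2ccccc2)c(OC)c1)c1cc(C2OCCO2)cc(OC)c1OCc1ccccc1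
F7 | step 9 | (2R)-2-[2-(benzyloxy)-5-(1,3-dioxolan-2-yl)-3-methoxyphenyl]-3-[4-(benzyloxy)-3,5-dimethoxyphenyl]propanoic acid | OC(=O)[C@H](Cc1cc(OC)c(OCc2ccccc2)c(OC)c1)c1cc(C2OCCO2)cc(OC)c1OCc1ccccc1
F8 | step 3 | diethyl 2-[2-(benzyloxy)-5-(1,3-dioxolan-2-yl)-3-methoxyphenyl]propanedioate | CCOC(=O)C(C(=O)OCC)c1cc(C2OCCO2)cc(OC)c1OCc1ccccc1
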